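The runs stem from a simulated flask from invented constants, noise included.

In the first 0.65 h, the green flask makes 26.5 mM of product and the grey flask, charged with 60.0 mM of product, makes 25.9 mM. The gap of 0.600 mM compares with a scatter of 1 mM, so this pair of readings shows no effect of added product on the rate.

| flask | substrate | coupling partner | free catalyst | product | time |
|---|---|---|---|---|---|
| green | 120 mM | 180 mM | 12.0 mM |  |  |
| grey | 120 mM | 180 mM | 12.0 mM | 60.0 mM |  |
| red | 240 mM | 180 mM | 4.00 mM |  | 3.9 h |

- green run (time / h: [product] / mM): 0.65: 26.5; 1.3: 44.5; 1.9: 56.7; 2.6: 66.9; 3.2: 75.6; 3.9: 81.6
- grey run (time / h: [product] / mM): 0.65: 85.9; 1.3: 105.1; 1.9: 115.0; 2.6: 128.2; 3.2: 133.3; 3.9: 139.7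

(standard deviation of a reading: 1 mM)

- product in the red run at 3.9 h, as a share of the substrate charged

Can one constant then carry the green run? Integrating rate = k[substrate][coupling partner] to the last green reading gives 2.29 L mol⁻¹ h⁻¹. This apparent second-order constant, the rate of product formation divided by [substrate][coupling partner], comes out at 2.31 L mol⁻¹ h⁻¹ from the first green reading, a ratio of 0.991. Within these two green readings, one constant serves.

What does it give in the red flask? There the coupling partner is the limiting reagent, 180 mM against 240 mM of substrate, so the share cannot pass 75.0%. The red flask holds a third of the green catalyst charge. Taking the constant as blind to catalyst, which is the zero of the scale, the same integrated form gives 55.4%. A constant that falls with the catalyst charge gives less in the red flask. The green and grey runs share one catalyst charge, so they cannot show such a fall, and this reckoning commits to 55.4% as the mark for a constant that does not fall, and to no lower figure.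

The forecast is 33%, below that mark, and it says of its own ground: “The catalyst order is untested.”

The red flask gives 45.5%. Its charge of free catalyst, 4.00 mM, is smaller than the impurity present from the start, 6.84 mM, and the two react at once to spent catalyst.

    2 free catalyst ⇌ catalyst dimer, settled at all times (1430 L mol⁻¹)
    free catalyst + substrate + coupling partner → product + free catalyst (752.4 L² mol⁻² h⁻¹)
    free catalyst + impurity → spent catalyst
    substrate + coupling partner → product (1.397 L mol⁻¹ h⁻¹)

Read through the same integrated form, the red result gives 1.40 L mol⁻¹ h⁻¹, which is 0.611 of the green constant. The green constant stands 0.890 L mol⁻¹ h⁻¹ above it.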